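Ring C of the isoflavan is disconnected through O1–C2 and C3–C4. Because C4 is an unsubstituted methylene on the trioxygenated ring A and C3 carries ring B, these atoms map onto an o-quinone methide (O1, C8a, C4a, C4) and an (E)-β-aryl enol ether (C2, C3). One inverse-demand hetero-Diels–Alder reaction joins both halves, closes ring C and sets C3 under the control of a trans-2-phenylcyclohexyl group on the enol ether oxygen. Its precursors are the O-Boc salicyl alcohol of ring A and the enol ether made from a 5-silyloxy-2,2-dimethylchromene-8-carbaldehyde. Reductive removal of the acetal oxygen, C8 formylation, chelation-guided O7 demethylation and desilylation finish the synthesis.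

Key step: step 8

Assumption: the enol ether is taken to react as its s-trans conformer with the carbinol C–H in the enol ether plane, so that the phenyl group covers one alkene face; on this model the (1R,2S)-alcohol (both antipodes are commercial) leads to 3R and is the one used.

Step 1
Reactants: 1 2-hydroxy-4,6-dimethoxybenzaldehyde
Product: 2 tert-butyl 2-formyl-3,5-dimethoxyphenyl carbonate
Conditions: Boc2O (1.2 equiv), i-Pr2NEt, DMAP (cat.), THF, rt
Reagents that add atoms: di-tert-butyl dicarbonate, CC(C)(C)OC(=O)OC(=O)OC(C)(C)C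
Why: DMAP-catalysed O-acylation of a phenol by Boc2O (aryl carbonate formation) should proceed cleanly because the acylpyridinium ion is reactive enough for the hydrogen-bonded hydroxyl and leaves the aldehyde untouched.

Step 2
Reactants: 2 tert-butyl 2-formyl-3,5-dimethoxyphenyl carbonate
Product: 3 tert-butyl 2-(hydroxymethyl)-3,5-dimethoxyphenyl carbonate
Conditions: BH3·THF (1.0 equiv), THF, 0 °C; then pH 7 buffer
Reagents that add atoms: none
Why: Chemoselective borane reduction of an aldehyde gives a neutral boron alkoxide instead of a free metal alkoxide, so the neighbouring carbonate should neither migrate nor release the quinone methide prematurely, which a basic borohydride reduction would risk.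

Step 3
Reactants: 4 2,4-dihydroxybenzaldehyde
Product: 5 2-hydroxy-4-[(triisopropylsilyl)oxy]benzaldehyde
Conditions: TIPSCl (1.05 equiv), imidazole, CH2Cl2, 0 °C to rt
Reagents that add atoms: chlorotriisopropylsilane, CC(C)[Si](Cl)(C(C)C)C(C)C
Why: Regioselective silylation of the more acidic, unchelated O4 (O2 is locked in a hydrogen bond to the formyl group) blocks the position whose propargylation would lead to the 6-formyl-5-hydroxychromene, the wrong ring B isomer; TIPS is chosen because the aryl silyl ether must later withstand carbonate base, a Grignard base and Lewis acids.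

Step 4
Reactants: 5 2-hydroxy-4-[(triisopropylsilyl)oxy]benzaldehyde; 6 3-chloro-3-methylbut-1-yne
Product: 7 2-[(2-methylbut-3-yn-2-yl)oxy]-4-[(triisopropylsilyl)oxy]benzaldehyde
Conditions: DBU (1.5 equiv), CuCl2·2H2O (1 mol%), MeCN, 0 °C to rt
Reagents that add atoms: none
Why: Copper-catalysed O-propargylation of a phenol with a tertiary propargylic chloride, in which a copper acetylide–allenylidene species is captured by the phenoxide at the tertiary carbon, is the method suited to hindered, electron-poor salicylaldehyde-type phenols.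

Step 5
Reactants: 7 2-[(2-methylbut-3-yn-2-yl)oxy]-4-[(triisopropylsilyl)oxy]benzaldehyde
Product: 10 2,2-dimethyl-5-[(triisopropylsilyl)oxy]-2H-chromene-8-carbaldehyde, via allenylphenol 8 (not isolated), via dienone 9 (not isolated)
Conditions: PhNEt2, 185 °C
Reagents that add atoms: none
Why: Aryl propargyl ether Claisen rearrangement: the [3,3] shift can only reach C3 because the other ortho carbon carries the formyl group, after which enolisation to 8, a [1,5]-hydrogen shift to 9 and oxa-6π electrocyclisation should close the 2,2-dimethylpyran with its oxygen ortho to the formyl carbon, as ring B of the target requires.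

Step 6
Reactants: 10 2,2-dimethyl-5-[(triisopropylsilyl)oxy]-2H-chromene-8-carbaldehyde
Product: 11 8-[(E)-2-iodoethenyl]-2,2-dimethyl-5-[(triisopropylsilyl)oxy]-2H-chromene
Conditions: CrCl2 (6 equiv), CHI3 (2 equiv), THF–1,4-dioxane, 0 °C to rt
Reagents that add atoms: iodoform, IC(I)I
Why: Takai iodo-olefination: the geminal dichromium species from CHI3 adds to the aldehyde and eliminates through the less crowded arrangement, so the (E)-iodoalkene should dominate (the dioxane cosolvent reinforces this) and any minor (Z)-isomer is removed by chromatography.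

Step 7
Reactants: 11 8-[(E)-2-iodoethenyl]-2,2-dimethyl-5-[(triisopropylsilyl)oxy]-2H-chromene; 12 (1R,2S)-trans-2-phenylcyclohexanol
Product: 13 8-[(E)-2-{[(1R,2S)-2-phenylcyclohexyl]oxy}ethenyl]-2,2-dimethyl-5-[(triisopropylsilyl)oxy]-2H-chromene
Conditions: CuI (10 mol%), 3,4,7,8-tetramethyl-1,10-phenanthroline (20 mol%), Cs2CO3 (2 equiv), 12 (2 equiv), toluene, 80 °C
Reagents that add atoms: none
Why: Ullmann-type copper-catalysed C–O coupling of a vinyl iodide with a secondary alcohol proceeds with retention of the alkene geometry and does not touch the C–O bond of the carbinol, so the (E)-configuration and both stereocentres of the auxiliary should be carried over unchanged.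

Step 8
Reactants: 3 tert-butyl 2-(hydroxymethyl)-3,5-dimethoxyphenyl carbonate; 13 8-[(E)-2-{[(1R,2S)-2-phenylcyclohexyl]oxy}ethenyl]-2,2-dimethyl-5-[(triisopropylsilyl)oxy]-2H-chromene
Product: 16 (2S,3R)-3-{2,2-dimethyl-5-[(triisopropylsilyl)oxy]-2H-chromen-8-yl}-5,7-dimethoxy-2-{[(1R,2S)-2-phenylcyclohexyl]oxy}chromane (2,3-trans), via phenoxide 14 (not isolated), via quinone methide 15 (not isolated)
Conditions: 3 (2.0 equiv), 13 (1.0 equiv), t-BuMgCl (2.05 equiv, slow addition), toluene, −78 °C to rt; aq. NH4Cl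
Reagents that add atoms: none
Why: t-BuMgCl deprotonates the benzylic alcohol of 3, the magnesium alkoxide takes over the Boc group to give phenoxide 14, and loss of tert-butyl carbonate unveils quinone methide 15 (O1=C8a–C4a=C4H2 in chroman numbering), an electron-poor 1-oxadiene that is trapped in a concerted but asynchronous inverse-electron-demand hetero-Diels–Alder reaction by the electron-rich alkene of 13. The closest known reaction type is the low-temperature anionic generation of o-quinone methides from O-Boc salicyl alcohols with their diastereoselective [4+2] capture by trans-2-phenylcyclohexyl enol ethers. Ring C is closed by intermolecular [4+2] cycloaddition (a 4π+2π annulation of two fragments, not the cyclisation of a tethered chain), O1–C2 and C3–C4 forming in the same step while ring A regains aromaticity. C3 is set by the auxiliary, whose phenyl group covers one face of the s-trans enol ether so that C4 bonds to the open face, and C2 follows from suprafacial addition across the (E)-alkene (2,3-trans) and is erased in step 9. Regioselectivity (C4 to the aryl-bearing carbon, O1 to the alkoxy carbon) is secured by the matched polarity of the methide carbon and the enol ether β-carbon, and chemoselectivity over the chromene alkene by the much higher nucleophilicity of the enol ether. Adducts from the minor face or from residual (Z)-13 still carry the auxiliary, are diastereomers of 16 and should be separable before the auxiliary is removed.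

Step 9
Reactants: 16 (2S,3R)-3-{2,2-dimethyl-5-[(triisopropylsilyl)oxy]-2H-chromen-8-yl}-5,7-dimethoxy-2-{[(1R,2S)-2-phenylcyclohexyl]oxy}chromane
Product: 18 (3R)-3-{2,2-dimethyl-5-[(triisopropylsilyl)oxy]-2H-chromen-8-yl}-5,7-dimethoxychromane, via oxocarbenium ion 17 (not isolated)
Conditions: Et3SiH (5 equiv), BF3·OEt2 (2 equiv), CH2Cl2, −78 to −40 °C; aq. NaHCO3
Reagents that add atoms: none
Why: Ionic reduction of a mixed acetal: BF3 ionises the exocyclic C2–O bond (the cyclohexyl oxygen is the more basic one and O1 stabilises cation 17) and Et3SiH delivers hydride to C2, while low temperature and excess silane are meant to keep hydride capture faster than proton loss from C3, whose configuration is not otherwise involved.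

Step 10
Reactants: 18 (3R)-3-{2,2-dimethyl-5-[(triisopropylsilyl)oxy]-2H-chromen-8-yl}-5,7-dimethoxychromane
Product: 20 (3R)-3-{2,2-dimethyl-5-[(triisopropylsilyl)oxy]-2H-chromen-8-yl}-5,7-dimethoxychromane-8-carbaldehyde, via iminium chloride 19 (not isolated)
Conditions: POCl3 (1.3 equiv), DMF, 0 °C to rt; then aq. NaOAc
Reagents that add atoms: N,N-dimethylformamide, CN(C)C=O; water, O
Why: Vilsmeier–Haack formylation: the phloroglucinol-type ring A is far more nucleophilic than ring B or the chromene alkene, and the bulky chloroiminium ion should prefer C8, flanked by the tied-back ring oxygen O1, over C6 between two freely rotating methoxy groups; hydrolysis of iminium salt 19 on work-up supplies the aldehyde oxygen.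

Step 11
Reactants: 20 (3R)-3-{2,2-dimethyl-5-[(triisopropylsilyl)oxy]-2H-chromen-8-yl}-5,7-dimethoxychromane-8-carbaldehyde
Product: 21 (3R)-3-{2,2-dimethyl-5-[(triisopropylsilyl)oxy]-2H-chromen-8-yl}-7-hydroxy-5-methoxychromane-8-carbaldehyde
Conditions: MgI2·OEt2 (2.5 equiv), THF–toluene, 60 °C; aq. NH4Cl
Reagents that add atoms: none
Why: Chelation-controlled ether cleavage: magnesium bridges the formyl oxygen and O7 and iodide removes the activated methyl group by SN2 attack, whereas the 5-methoxy group para to the aldehyde cannot chelate and the other chelating oxygen, O1, could only be cleaved by attack at the β-branched ring carbon C2, which is much slower than attack at methyl.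

Step 12
Reactants: 21 (3R)-3-{2,2-dimethyl-5-[(triisopropylsilyl)oxy]-2H-chromen-8-yl}-7-hydroxy-5-methoxychromane-8-carbaldehyde
Product: 22 (3R)-7-hydroxy-3-(5-hydroxy-2,2-dimethyl-2H-chromen-8-yl)-5-methoxychromane-8-carbaldehyde (target)
Conditions: TBAF (1.2 equiv), AcOH (1.2 equiv), THF, 0 °C
Reagents that add atoms: none
Why: Fluoride-mediated desilylation of an aryl silyl ether is driven by Si–F bond formation; buffering with acetic acid keeps the medium near neutral for the salicylaldehyde and the chromene, and C3 is not affected.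

Compound list
1 | 2-hydroxy-4,6-dimethoxybenzaldehyde | COc1cc(O)c(C=O)c(OC)c1 | starting material
2 | tert-butyl 2-formyl-3,5-dimethoxyphenyl carbonate | COc1cc(OC)c(C=O)c(OC(=O)OC(C)(C)C)c1 | intermediate
3 | tert-butyl 2-(hydroxymethyl)-3,5-dimethoxyphenyl carbonate | COc1cc(OC)c(CO)c(OC(=O)OC(C)(C)C)c1 | intermediate
4 | 2,4-dihydroxybenzaldehyde | O=Cc1ccc(O)cc1O | starting material
5 | 2-hydroxy-4-[(triisopropylsilyl)oxy]benzaldehyde | O=Cc1ccc(O[Si](C(C)C)(C(C)C)C(C)C)cc1O | intermediate
6 | 3-chloro-3-methylbut-1-yne | CC(C)(Cl)C#C | starting material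
7 | 2-[(2-methylbut-3-yn-2-yl)oxy]-4-[(triisopropylsilyl)oxy]benzaldehyde | O=Cc1ccc(O[Si](C(C)C)(C(C)C)C(C)C)cc1OC(C)(C)C#C | intermediate
8 | 2-hydroxy-3-(3-methylbuta-1,2-dien-1-yl)-4-[(triisopropylsilyl)oxy]benzaldehyde (allenylphenol, formed in situ) | O=Cc1ccc(O[Si](C(C)C)(C(C)C)C(C)C)c(C=C=C(C)C)c1O | intermediate
9 | (5Z)-5-(3-methylbut-2-en-1-ylidene)-6-oxo-4-[(triisopropylsilyl)oxy]cyclohexa-1,3-diene-1-carbaldehyde (dienone, formed in situ) | CC(C)=C/C=C1\C(=O)C(C=O)=CC=C1O[Si](C(C)C)(C(C)C)C(C)C | intermediate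
10 | 2,2-dimethyl-5-[(triisopropylsilyl)oxy]-2H-chromene-8-carbaldehyde | CC1(C)C=Cc2c(O[Si](C(C)C)(C(C)C)C(C)C)ccc(C=O)c2O1 | intermediate
11 | 8-[(E)-2-iodoethenyl]-2,2-dimethyl-5-[(triisopropylsilyl)oxy]-2H-chromene | CC1(C)C=Cc2c(O[Si](C(C)C)(C(C)C)C(C)C)ccc(/C=C/I)c2O1 | intermediate
12 | (1R,2S)-trans-2-phenylcyclohexanol | O[C@@H]1CCCC[C@H]1c1ccccc1 | starting material
13 | 8-[(E)-2-{[(1R,2S)-2-phenylcyclohexyl]oxy}ethenyl]-2,2-dimethyl-5-[(triisopropylsilyl)oxy]-2H-chromene | CC1(C)C=Cc2c(O[Si](C(C)C)(C(C)C)C(C)C)ccc(/C=C/O[C@@H]3CCCC[C@H]3c3ccccc3)c2O1 | intermediate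
14 | chloromagnesium 2-{[(tert-butoxycarbonyl)oxy]methyl}-3,5-dimethoxyphenolate (formed in situ) | COc1cc(OC)c(COC(=O)OC(C)(C)C)c([O-])c1.[Mg+2].[Cl-] | intermediate
15 | 3,5-dimethoxy-6-methylidenecyclohexa-2,4-dien-1-one (o-quinone methide, formed in situ) | O=C1C=C(OC)C=C(OC)C1=C | intermediate
16 | (2S,3R)-3-{2,2-dimethyl-5-[(triisopropylsilyl)oxy]-2H-chromen-8-yl}-5,7-dimethoxy-2-{[(1R,2S)-2-phenylcyclohexyl]oxy}chromane | COc1cc(OC)cc2c1C[C@H](c1ccc(O[Si](C(C)C)(C(C)C)C(C)C)c3c1OC(C)(C)C=C3)[C@@H](O[C@@H]1CCCC[C@H]1c1ccccc1)O2 | intermediate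
17 | (3R)-3-{2,2-dimethyl-5-[(triisopropylsilyl)oxy]-2H-chromen-8-yl}-5,7-dimethoxy-3,4-dihydrochromenylium trifluoro{[(1R,2S)-2-phenylcyclohexyl]oxy}borate (formed in situ) | COc1cc(OC)cc2c1C[C@H](c1ccc(O[Si](C(C)C)(C(C)C)C(C)C)c3c1OC(C)(C)C=C3)C=[O+]2.F[B-](F)(F)O[C@@H]1CCCC[C@H]1c1ccccc1 | intermediate
18 | (3R)-3-{2,2-dimethyl-5-[(triisopropylsilyl)oxy]-2H-chromen-8-yl}-5,7-dimethoxychromane | COc1cc(OC)cc2c1C[C@H](c1ccc(O[Si](C(C)C)(C(C)C)C(C)C)c3c1OC(C)(C)C=C3)CO2 | intermediate
19 | N-{[(3R)-3-{2,2-dimethyl-5-[(triisopropylsilyl)oxy]-2H-chromen-8-yl}-5,7-dimethoxychroman-8-yl]methylidene}-N-methylmethanaminium chloride (formed in situ) | COc1cc(OC)c(C=[N+](C)C)c2c1C[C@H](c1ccc(O[Si](C(C)C)(C(C)C)C(C)C)c3c1OC(C)(C)C=C3)CO2.[Cl-] | intermediate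
20 | (3R)-3-{2,2-dimethyl-5-[(triisopropylsilyl)oxy]-2H-chromen-8-yl}-5,7-dimethoxychromane-8-carbaldehyde | COc1cc(OC)c(C=O)c2c1C[C@H](c1ccc(O[Si](C(C)C)(C(C)C)C(C)C)c3c1OC(C)(C)C=C3)CO2 | intermediate
21 | (3R)-3-{2,2-dimethyl-5-[(triisopropylsilyl)oxy]-2H-chromen-8-yl}-7-hydroxy-5-methoxychromane-8-carbaldehyde | COc1cc(O)c(C=O)c2c1C[C@H](c1ccc(O[Si](C(C)C)(C(C)C)C(C)C)c3c1OC(C)(C)C=C3)CO2 | intermediate
22 | (3R)-7-hydroxy-3-(5-hydroxy-2,2-dimethyl-2H-chromen-8-yl)-5-methoxychromane-8-carbaldehyde | COc1cc(O)c(C=O)c2c1C[C@H](c1ccc(O)c3c1OC(C)(C)C=C3)CO2 | target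

Total step count: 12. Longest linear sequence: 10 steps (steps 3 to 12, from compound 4).

Steps most likely to fail

Step 8. The stabilised dimethoxy quinone methide may oligomerise faster than the hindered β-aryl enol ether traps it, or the auxiliary may discriminate the alkene faces poorly because s-cis or exo pathways compete. The fallback replaces the cycloaddition by an oxazolidinone-controlled enolate alkylation (Evans alkylation) followed by Mitsunobu ring closure; it sets out from aldehydes 10 and 1 and returns to the route at isoflavan 18.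
- Ring B acid: Wittig reaction of 10 with Ph3P=CHOMe (from the phosphonium chloride and KHMDS, THF, 0 °C) should give the methyl enol ether F1. Hydrolysis (aq. HCl, THF) gives the arylacetaldehyde F2, and Pinnick oxidation (NaClO2, NaH2PO4, 2-methylbut-2-ene) the arylacetic acid F3.
- Imide: activation of F3 as the pivalic mixed anhydride (PivCl, Et3N) and N-acylation of lithiated (R)-4-benzyl-1,3-oxazolidin-2-one gives the imide F4.
- Ring A electrophile: 1 is O-allylated (allyl bromide, K2CO3, DMF) to the aldehyde F5, reduced (NaBH4, MeOH) to the benzyl alcohol F6 and converted (PBr3, Et2O, −20 °C) into the benzyl bromide F7, which is used at once.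
- Alkylation and closure: the sodium enolate of F4 (NaHMDS, THF, −78 °C) is alkylated by F7 on the face away from the benzyl group, giving the imide F8 with an (R)-configured α-carbon. LiBH4 releases the auxiliary and gives the primary alcohol F9. Pd(PPh3)4 with morpholine removes the allyl group to give the phenol alcohol F10, and PPh3/DIAD in THF forms the O1–C2 bond to deliver 18.

Step 9. The C2 oxocarbenium ion may lose the benzylic proton at C3 to give the isoflav-2-ene, whose reprotonation would erode the C3 configuration, and traces of Brønsted acid may hydrogenate the chromene alkene ionically. The fallback avoids hydride capture of a cation; it sets out from 16 and returns at 18. Mild aqueous acid (PPTS, acetone–water, 40 °C) should hydrolyse 16 to the lactol F11, the cation being intercepted at once by water and the auxiliary being released. NaBH4 in EtOH at 0 °C reduces the open hydroxy aldehyde tautomer as it forms to the phenol alcohol F10 described above, and PPh3/DIAD recloses the O1–C2 bond to give 18.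

Step 10. Electrophilic attack may compete at C6, go on to diformylation, or be accompanied by acid-promoted loss of the silyl group. The fallback installs the formyl group through a halogen handle; it sets out from 18 and returns at 20. NBS in CH2Cl2 at −78 °C should brominate the trioxygenated ring at the less hindered C8, a preference typical of 5,7-dialkoxychromans, to give the bromide F12, whose regiochemistry can be secured before it is used. Bromine–lithium exchange (n-BuLi, THF, −78 °C) and quenching with DMF then give 20.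

Further compounds
F1 | step 8 | 8-(2-methoxyethenyl)-2,2-dimethyl-5-[(triisopropylsilyl)oxy]-2H-chromene (E/Z mixture) | COC=Cc1ccc(O[Si](C(C)C)(C(C)C)C(C)C)c2c1OC(C)(C)C=C2
F2 | step 8 | {2,2-dimethyl-5-[(triisopropylsilyl)oxy]-2H-chromen-8-yl}acetaldehyde | O=CCc1ccc(O[Si](C(C)C)(C(C)C)C(C)C)c2c1OC(C)(C)C=C2
F3 | step 8 | {2,2-dimethyl-5-[(triisopropylsilyl)oxy]-2H-chromen-8-yl}acetic acid | OC(=O)Cc1ccc(O[Si](C(C)C)(C(C)C)C(C)C)c2c1OC(C)(C)C=C2
F4 | step 8 | (4R)-4-benzyl-3-({2,2-dimethyl-5-[(triisopropylsilyl)oxy]-2H-chromen-8-yl}acetyl)-1,3-oxazolidin-2-one | O=C(Cc1ccc(O[Si](C(C)C)(C(C)C)C(C)C)c2c1OC(C)(C)C=C2)N1C(=O)OC[C@H]1Cc1ccccc1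
F5 | step 8 | 2-(allyloxy)-4,6-dimethoxybenzaldehyde | C=CCOc1cc(OC)cc(OC)c1C=O
F6 | step 8 | [2-(allyloxy)-4,6-dimethoxyphenyl]methanol | C=CCOc1cc(OC)cc(OC)c1CO
F7 | step 8 | 1-(allyloxy)-2-(bromomethyl)-3,5-dimethoxybenzene | C=CCOc1cc(OC)cc(OC)c1CBr
F8 | step 8 | (4R)-4-benzyl-3-[(2R)-3-[2-(allyloxy)-4,6-dimethoxyphenyl]-2-{2,2-dimethyl-5-[(triisopropylsilyl)oxy]-2H-chromen-8-yl}propanoyl]-1,3-oxazolidin-2-one | O=C([C@H](Cc1c(OCC=C)cc(OC)cc1OC)c1ccc(O[Si](C(C)C)(C(C)C)C(C)C)c2c1OC(C)(C)C=C2)N1C(=O)OC[C@H]1Cc1ccccc1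
F9 | step 8 | (2R)-3-[2-(allyloxy)-4,6-dimethoxyphenyl]-2-{2,2-dimethyl-5-[(triisopropylsilyl)oxy]-2H-chromen-8-yl}propan-1-ol | OC[C@H](Cc1c(OCC=C)cc(OC)cc1OC)c1ccc(O[Si](C(C)C)(C(C)C)C(C)C)c2c1OC(C)(C)C=C2
F10 | step 8 | 2-[(2R)-2-{2,2-dimethyl-5-[(triisopropylsilyl)oxy]-2H-chromen-8-yl}-3-hydroxypropyl]-3,5-dimethoxyphenol | OC[C@H](Cc1c(O)cc(OC)cc1OC)c1ccc(O[Si](C(C)C)(C(C)C)C(C)C)c2c1OC(C)(C)C=C2
F11 | step 9 | (3R)-3-{2,2-dimethyl-5-[(triisopropylsilyl)oxy]-2H-chromen-8-yl}-5,7-dimethoxychroman-2-ol (anomeric mixture) | COc1cc(OC)cc2c1C[C@H](c1ccc(O[Si](C(C)C)(C(C)C)C(C)C)c3c1OC(C)(C)C=C3)C(O)O2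
F12 | step 10 | (3R)-8-bromo-3-{2,2-dimethyl-5-[(triisopropylsilyl)oxy]-2H-chromen-8-yl}-5,7-dimethoxychromane | COc1cc(OC)c(Br)c2c1C[C@H](c1ccc(O[Si](C(C)C)(C(C)C)C(C)C)c3c1OC(C)(C)C=C3)CO2
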